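## Analysis of the target

Target 19 is methyl 3-[(2S,3R)-2-(4-hydroxy-3,5-dimethoxyphenyl)-3-(hydroxymethyl)-7-methoxy-2,3-dihydro-1-benzofuran-5-yl]propanoate, a neolignan of the phenylcoumaran type. Its core is a 2,3-dihydrobenzofuran (O1, C2, C3, C3a, C7a) with a methoxy group at C7 and a methyl propanoate chain at C5. C2 carries a syringyl-type aryl group with a free para phenol, and C3 carries a hydroxymethyl group. The only stereocentres are the adjacent C2 (S) and C3 (R), with their substituents trans; reading the SMILES gives (2S,3R). No other stereocentre is available to relay relative or absolute configuration.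

The sensitive points are three. The C2–O1 bond is a benzylic aryl ether activated by the para hydroxyl group, so acid or strong base can open it through a p-quinone methide and scramble C2, and it can also be hydrogenolysed. The free electron-rich phenol is easily oxidised. The methyl ester rules out hydride reagents and hard nucleophiles late in the route.

The difficulty is to join two differently oxygenated arenes through a two-carbon unit of defined absolute configuration that has no carbonyl group in its final oxidation state, and to attach C3 to the single correct aromatic position. The strategy rests on one feature: C2 is a single carbon, bearing one aryl group and one hydrogen, that bridges O1 and C3. The remaining four ring atoms O1–C7a–C3a–C3 are a phenol oxygen, two aromatic carbons and an ortho benzylic carbon, which is the skeleton of an o-quinone methide. The guaiacol ring has only one free position ortho to its phenol, and that fixes where C3 is attached.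

## Retrosynthetic reasoning

**19 to 18.** Only protecting groups are removed: the O–benzyl bond on the phenol of the C2 aryl ring and the O–benzyl bond on the primary alcohol at C3. The phenol must be masked because, in the one-carbon partner, a free para phenol would be deprotonated before the benzylic position and would expel the sulfide. The primary alcohol is masked so that no free hydroxyl group sits next to the quinone methide carbon. Benzyl on both oxygens survives every earlier step and both come off in one neutral hydrogenolysis that leaves the methyl ester and the para-hydroxybenzylic C2 centre alone. The forward step must stop before the ring C2–O1 bond is attacked.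

**18 to 6 and 14, through 15, 16 and 17.** The two ring bonds at C2 are cut, C2–C3 and O1–C2. Cutting both at the same atom leaves a one-carbon fragment and a four-atom fragment, each derived from a simple arene. Cutting O1–C7a or C3–C3a instead would need metal-mediated bond formation at a crowded, fully substituted aromatic carbon, and the C2/C3 pair would have to be built beforehand. The gain is that the ring, two skeletal bonds and both stereocentres arise in one convergent operation from two fragments that already carry every final substituent. The chirality sits in a sulfide auxiliary that is released. Compound 6 may be racemic because its sp3 centre becomes planar in 15. The forward reaction has to generate 15 and 16 side by side with one base, form C–C before C–O, select one face of 16, and close 17 with inversion.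

**6 to 4 and 5.** The C–S bond is cut. The sulfonyl group is chosen as the benzylic leaving group because the resulting phenol is a stable solid that releases sulfinate as soon as the phenol is deprotonated, whereas the hydroxyl group of 4 would not leave under base. The forward reaction is an acid-mediated benzylic substitution.

**4 to 1 and 2, through 3.** The aryl–carbon bond C3–C3a, ortho to the phenol oxygen, is cut. Compound 1 already carries the propanoate chain and the methoxy group, and 2 supplies C3 with its protected hydroxymethyl group. The forward reaction must be ortho-specific, which the magnesium phenoxide 3 ensures by binding the aldehyde. A one-pot acid condensation of 1, 2 and the acid form of 5 was set aside: 1 is a weak Friedel–Crafts partner for an aliphatic aldehyde, and acid also opens the position para to the methoxy group to attack.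

**14 to 13 and 9.** The S–CH2 bond is cut. The C2 symmetry of 9 means that alkylation at either sulfur lone pair gives the same salt. Bromide 13 goes back through alcohol 12 and aldehyde 11 to 10 by functional-group changes only.

**9 to 8 to 7.** Both C–S bonds are cut. Two displacements with inversion convert the commercially available diol 7, through 8, into the trans thiolane 9 of opposite descriptor.

## Alternatives that were turned down

**Alternative 1:** The C2–C3 bond is disconnected as a carbenoid C–H insertion. The diazo ester A2, methyl 2-{2-[(4-benzyloxy-3,5-dimethoxyphenyl)methoxy]-5-bromo-3-methoxyphenyl}-2-diazoacetate, would be decomposed by the divalent rhodium carboxylate Rh2(R-PTTL)4, dirhodium tetrakis[N-phthaloyl-(R)-tert-leucinate]. The carbenoid inserts into one of the two enantiotopic benzylic C–H bonds of the ortho benzylic ether and closes the ring to the 3-carboxylate A1.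
- For it: the chirality is catalytic, both stereocentres come from the catalyst, and an electron-rich benzylic C–H bond next to oxygen is an ideal insertion site. On catalyst economy and on avoiding a labile quinone methide it is stronger than the chosen route.
- Against it: insertions of this kind tend to give the cis ester first, so A1 needs an epimerisation at C3. After the key step the C3 ester must still be reduced to the alcohol, and the C5 bromide must be turned into the propanoate chain by a Heck coupling and hydrogenation. That order is forced because two methyl esters could not be told apart. A diazo transfer and a tetrasubstituted phenylacetate are also needed.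
- Comparison: the chosen route gives up catalytic chirality but delivers both arenes with their final substituents and the C3 carbon at its final oxidation level, so only one deprotection follows the ring closure.

**Alternative 2:** O1–C7a and C3–C3a are disconnected. Iodine–magnesium exchange on the iodo triflate A5 with iPrMgCl·LiCl would give a 3-borylaryne. The magnesium alkoxide of the erythro epoxy alcohol A4 adds to the aryne carbon next to boron. The aryl anion formed at C3a opens the epoxide at its internal carbon in a 5-exo closure, releasing the hydroxymethyl group and giving the boronate A3.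
- For it: the two stereocentres are fixed beforehand in A4 by well-understood epoxidation chemistry and are transferred stereospecifically (retention at C2, inversion at C3). No protecting group is needed on the primary alcohol. On predictability of configuration it is at least as strong as the chosen route.
- Against it: A4 would come from a kinetic-resolution epoxidation, which caps the yield at half. A5 is a 1,2,3,5-tetrasubstituted arene that needs several steps. The aryne must be generated by a Grignard reagent in the presence of a methyl ester. The regiochemistry of alkoxide addition depends on the boryl group. After the key step the boronate must still be oxidised and the new phenol methylated selectively.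
- Comparison: the chosen route has the C7 methoxy group in place from the start and reaches the ring in two steps from a commercial phenol. In exchange it accepts a stereochemical outcome that must be induced rather than transferred.

**Alternative 3:** Only O1–C7a is disconnected. The bromo alcohol A7, derived from an auxiliary-controlled syn aldol reaction, would be cyclised with CuI (monovalent copper), 3,4,7,8-tetramethyl-1,10-phenanthroline and Cs2CO3. The secondary benzylic hydroxyl group couples with the ortho aryl bromide to give the silyl ether A6 with both stereocentres retained.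
- For it: the C–O bond is formed at an aromatic carbon, so neither stereocentre is touched. Their relative and absolute configuration come from a dependable aldol reaction whose sense is known and whose diastereomers can be purified. On stereochemical certainty it is stronger than the chosen route.
- Against it: the aryl bromide of A7 is flanked by a methoxy group and a branched alkyl group, so the coupling needs heat and strong base on a benzylic alkoxide that can be oxidised or eliminated. The auxiliary must be attached and then removed reductively, which clashes with the side-chain methyl ester and forces that chain to be carried in another form. A brominated tetrasubstituted phenylacetic acid is required. Two deprotections follow. The linear sequence would be roughly twice as long.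
- Comparison: the chosen route is shorter and convergent and puts its risk in one step. Alternative 3 spreads lower risk over many more steps.

Key step: step 9

Assumption: ylide 16 is taken to expose to 15 the same face that ylides of this thiolane class expose to aryl aldehydes, where the (2R,5R)-sulfide leads to (S,S)-trans-diaryloxiranes; because the aryl group outranks C3 at C2 of the dihydrobenzofuran whereas the second oxirane carbon outranks the aryl group in the epoxide, that face corresponds to (2R) for the (2R,5R)-sulfide, so the (2S,5S)-sulfide 9 is used for the (2S,3R) target, and if the sense proved to be the reverse the same route would be run from the enantiomeric diol.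

## Route

Step 1
Reactants: 1 methyl 3-(4-hydroxy-3-methoxyphenyl)propanoate; 2 benzyloxyacetaldehyde
Product: 4 methyl 3-{3-[2-(benzyloxy)-1-hydroxyethyl]-4-hydroxy-5-methoxyphenyl}propanoate (racemic), via bromomagnesium phenoxide 3 (not isolated)
Conditions: EtMgBr (1.0 equiv), Et2O, 0 °C; solvent exchange to CH2Cl2; 2 (1.1 equiv), 0 °C to rt; sat. aq NH4Cl
Reagents that add atoms: ethylmagnesium bromide CC[Mg]Br (its Mg and Br are present in 3 only and leave on work-up)
Why: Ortho-specific hydroxyalkylation of a magnesium phenoxide: EtMgBr is consumed by the phenol far faster than it can add to the ester, and the aldehyde bound to magnesium in 3 is delivered through a six-membered chelate to the only free ortho carbon; the new carbinol centre is racemic, which is immaterial because it becomes planar in step 9.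

Step 2
Reactants: 4 methyl 3-{3-[2-(benzyloxy)-1-hydroxyethyl]-4-hydroxy-5-methoxyphenyl}propanoate; 5 sodium 4-methylbenzenesulfinate
Product: 6 methyl 3-{3-[2-(benzyloxy)-1-(4-methylphenylsulfonyl)ethyl]-4-hydroxy-5-methoxyphenyl}propanoate (racemic)
Conditions: 5 (1.5 equiv), HCO2H/H2O, THF, rt
Reagents that add atoms: none
Why: SN1-type benzylic substitution: acid ionises the o-hydroxybenzylic alcohol (cation stabilised by the ortho phenol) and the sulfinate captures it at sulfur; attack through oxygen is reversible under acid, so the sulfone accumulates, and the methyl ester and the benzyl ether tolerate aqueous formic acid at rt.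

Step 3
Reactants: 7 (2R,5R)-hexane-2,5-diol
Product: 8 (2R,5R)-hexane-2,5-diyl dimethanesulfonate
Conditions: MsCl (2.4 equiv), Et3N (3 equiv), CH2Cl2, −20 to 0 °C
Reagents that add atoms: methanesulfonyl chloride CS(=O)(=O)Cl
Why: O-Sulfonylation activates both secondary alcohols without touching their C–O bonds, so both (R) centres are kept.

Step 4
Reactants: 8 (2R,5R)-hexane-2,5-diyl dimethanesulfonate
Product: 9 (2S,5S)-2,5-dimethylthiolane
Conditions: Na2S·9H2O, DMSO, rt; distillation
Reagents that add atoms: sodium sulfide (used as the nonahydrate) [Na+].[Na+].[S-2]
Why: Double SN2 thioetherification: sulfide displaces one mesylate and the resulting thiolate displaces the other in a 5-exo-tet closure, each with inversion, which turns the (2R,5R) bis-mesylate into the trans (2S,5S) thiolane.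

Step 5
Reactants: 10 syringaldehyde (4-hydroxy-3,5-dimethoxybenzaldehyde)
Product: 11 4-(benzyloxy)-3,5-dimethoxybenzaldehyde
Conditions: BnBr, K2CO3, DMF, 60 °C
Reagents that add atoms: benzyl bromide BrCc1ccccc1
Why: Williamson ether synthesis; the phenoxide, although flanked by two methoxy groups, is alkylated cleanly by the reactive benzylic bromide in a dipolar aprotic solvent.

Step 6
Reactants: 11 4-(benzyloxy)-3,5-dimethoxybenzaldehyde
Product: 12 [4-(benzyloxy)-3,5-dimethoxyphenyl]methanol
Conditions: NaBH4, MeOH, 0 °C
Reagents that add atoms: none
Why: Chemoselective hydride reduction of the aldehyde; no other reducible group is present.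

Step 7
Reactants: 12 [4-(benzyloxy)-3,5-dimethoxyphenyl]methanol
Product: 13 2-(benzyloxy)-5-(bromomethyl)-1,3-dimethoxybenzene
Conditions: PBr3 (0.4 equiv), CH2Cl2, 0 °C
Reagents that add atoms: phosphorus tribromide BrP(Br)Br
Why: Bromination of a benzylic alcohol through its phosphite ester; the aryl benzyl and methyl ethers survive the short exposure at 0 °C.

Step 8
Reactants: 13 2-(benzyloxy)-5-(bromomethyl)-1,3-dimethoxybenzene; 9 (2S,5S)-2,5-dimethylthiolane
Product: 14 (2S,5S)-1-{[4-(benzyloxy)-3,5-dimethoxyphenyl]methyl}-2,5-dimethylthiolan-1-ium tetrafluoroborate
Conditions: NaBF4 (5 equiv), CH2Cl2/H2O, rt, dark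
Reagents that add atoms: sodium tetrafluoroborate [Na+].F[B-](F)(F)F
Why: SN2 S-alkylation of the sulfide by the benzylic bromide; exchanging bromide for tetrafluoroborate in the two-phase medium removes the nucleophilic counter-ion that would reverse the alkylation of this hindered sulfide, and C2 symmetry makes both sulfur lone pairs equivalent, so one sulfonium stereoisomer results.

Step 9
Reactants: 6 methyl 3-{3-[2-(benzyloxy)-1-(4-methylphenylsulfonyl)ethyl]-4-hydroxy-5-methoxyphenyl}propanoate; 14 (2S,5S)-1-{[4-(benzyloxy)-3,5-dimethoxyphenyl]methyl}-2,5-dimethylthiolan-1-ium tetrafluoroborate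
Product: 18 methyl 3-[(2S,3R)-2-(4-benzyloxy-3,5-dimethoxyphenyl)-3-(benzyloxymethyl)-7-methoxy-2,3-dihydrobenzofuran-5-yl]propanoate, via o-quinone methide 15 (not isolated), via sulfonium ylide 16 (not isolated), via betaine 17 (not isolated)
Conditions: 14 (1.3 equiv), Cs2CO3 (3 equiv), MeCN/CH2Cl2, −20 to 0 °C, slow addition of 6
Reagents that add atoms: none
Why: Cs2CO3 deprotonates the phenol of 6, whose phenoxide expels sulfinate in a 1,4-elimination to give o-quinone methide 15, while the same base converts 14 into the semistabilised benzylic ylide 16. The ylide carbon adds to the exocyclic carbon of 15 in a conjugate addition driven by rearomatisation, forming C2–C3 and the phenoxide betaine 17. The phenoxide oxygen then displaces the thiolane from the benzylic carbon in a 5-exo-tet SN2 closure that forms O1–C2 with inversion, the sulfonium group being a neutral leaving group on an electron-rich benzylic carbon. The closest known reaction type is the formal (4+1) annulation of sulfonium ylides with o-quinone methides made in situ from 2-(1-sulfonylalkyl)phenols, a Michael-initiated ring closure related to sulfur-ylide epoxidation and cyclopropanation. C2 is controlled by the (2S,5S)-thiolane: its C2 symmetry gives a single sulfonium species, the ylide adopts the conformer in which the aryl group avoids the flanking methyl group, and the other methyl group screens one face, so 15 is attacked from the open face and the inversion on closure turns this into (2S). C3 is controlled relative to C2 in the C–C bond-forming event: the approach that keeps the aryl group of 16 away from the benzyloxymethyl arm of 15 gives the anti betaine, whose closure places the two substituents trans, hence (3R). The step needs C-attack rather than O-attack on 15 and O-closure rather than C-closure of 17; the first is secured by the soft carbanion and the gain in aromaticity, the second because only the phenoxide oxygen can reach the benzylic carbon through a five-membered transition state without loss of aromaticity, and the racemic nature of 6 is irrelevant because its stereocentre vanishes in 15.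

Step 10
Reactants: 18 methyl 3-[(2S,3R)-2-(4-benzyloxy-3,5-dimethoxyphenyl)-3-(benzyloxymethyl)-7-methoxy-2,3-dihydrobenzofuran-5-yl]propanoate
Product: 19 methyl 3-[(2S,3R)-2-(4-hydroxy-3,5-dimethoxyphenyl)-3-(hydroxymethyl)-7-methoxy-2,3-dihydro-1-benzofuran-5-yl]propanoate
Conditions: H2 (1 atm), 10% Pd/C, EtOAc/MeOH, rt, stopped after uptake of 2 equiv H2
Reagents that add atoms: none
Why: Catalytic hydrogenolysis of benzyl ethers: the two unhindered primary benzylic C–O bonds should cleave before the secondary, ring-embedded C2–O1 bond, and the neutral medium leaves the methyl ester and the para-hydroxybenzylic C2 centre untouched.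

## Compound list

1 | methyl 3-(4-hydroxy-3-methoxyphenyl)propanoate (methyl dihydroferulate) | COC(=O)CCc1ccc(O)c(OC)c1 | starting material
2 | benzyloxyacetaldehyde | O=CCOCc1ccccc1 | starting material
3 | bromomagnesium 2-methoxy-4-(3-methoxy-3-oxopropyl)phenoxide | COC(=O)CCc1ccc(O[Mg]Br)c(OC)c1 | intermediate
4 | methyl 3-{3-[2-(benzyloxy)-1-hydroxyethyl]-4-hydroxy-5-methoxyphenyl}propanoate (racemic) | COC(=O)CCc1cc(OC)c(O)c(c1)C(O)COCc1ccccc1 | intermediate
5 | sodium 4-methylbenzenesulfinate | Cc1ccc(cc1)S(=O)[O-].[Na+] | starting material
6 | methyl 3-{3-[2-(benzyloxy)-1-(4-methylphenylsulfonyl)ethyl]-4-hydroxy-5-methoxyphenyl}propanoate (racemic) | COC(=O)CCc1cc(OC)c(O)c(c1)C(COCc1ccccc1)S(=O)(=O)c1ccc(C)cc1 | intermediate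
7 | (2R,5R)-hexane-2,5-diol | C[C@@H](O)CC[C@@H](C)O | starting material
8 | (2R,5R)-hexane-2,5-diyl dimethanesulfonate | C[C@@H](OS(C)(=O)=O)CC[C@@H](C)OS(C)(=O)=O | intermediate
9 | (2S,5S)-2,5-dimethylthiolane | C[C@H]1CC[C@H](C)S1 | intermediate
10 | syringaldehyde (4-hydroxy-3,5-dimethoxybenzaldehyde) | COc1cc(C=O)cc(OC)c1O | starting material
11 | 4-(benzyloxy)-3,5-dimethoxybenzaldehyde | COc1cc(C=O)cc(OC)c1OCc1ccccc1 | intermediate
12 | [4-(benzyloxy)-3,5-dimethoxyphenyl]methanol | COc1cc(CO)cc(OC)c1OCc1ccccc1 | intermediate
13 | 2-(benzyloxy)-5-(bromomethyl)-1,3-dimethoxybenzene | COc1cc(CBr)cc(OC)c1OCc1ccccc1 | intermediate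
14 | (2S,5S)-1-{[4-(benzyloxy)-3,5-dimethoxyphenyl]methyl}-2,5-dimethylthiolan-1-ium tetrafluoroborate | C[C@H]1CC[C@H](C)[S+]1Cc1cc(OC)c(OCc2ccccc2)c(OC)c1.F[B-](F)(F)F | intermediate
15 | methyl 3-{(3E)-3-[2-(benzyloxy)ethylidene]-5-methoxy-4-oxocyclohexa-1,5-dien-1-yl}propanoate (o-quinone methide) | COC(=O)CCC1=C/C(=C\COCc2ccccc2)C(=O)C(OC)=C1 | intermediate
16 | [4-(benzyloxy)-3,5-dimethoxyphenyl][(2S,5S)-2,5-dimethylthiolan-1-ium-1-yl]methanide (sulfonium ylide) | C[C@H]1CC[C@H](C)[S+]1[CH-]c1cc(OC)c(OCc2ccccc2)c(OC)c1 | intermediate
17 | 2-{(1R,2R)-3-(benzyloxy)-1-[4-(benzyloxy)-3,5-dimethoxyphenyl]-1-[(2S,5S)-2,5-dimethylthiolan-1-ium-1-yl]propan-2-yl}-6-methoxy-4-(3-methoxy-3-oxopropyl)phenolate (anti betaine) | COC(=O)CCc1cc(OC)c([O-])c(c1)[C@H](COCc1ccccc1)[C@H](c1cc(OC)c(OCc2ccccc2)c(OC)c1)[S+]1[C@@H](C)CC[C@@H]1C | intermediate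
18 | methyl 3-[(2S,3R)-2-(4-benzyloxy-3,5-dimethoxyphenyl)-3-(benzyloxymethyl)-7-methoxy-2,3-dihydrobenzofuran-5-yl]propanoate | COC(=O)CCc1cc(OC)c2c(c1)[C@H](COCc1ccccc1)[C@@H](c1cc(OC)c(OCc3ccccc3)c(OC)c1)O2 | intermediate
19 | methyl 3-[(2S,3R)-2-(4-hydroxy-3,5-dimethoxyphenyl)-3-(hydroxymethyl)-7-methoxy-2,3-dihydro-1-benzofuran-5-yl]propanoate | COC(=O)CCc1cc(OC)c2c(c1)[C@H](CO)[C@@H](c1cc(OC)c(O)c(OC)c1)O2 | target

## Step count and least certain steps

Total step count: 10. Longest linear sequence: 6 steps (steps 5, 6, 7, 8, 9 and 10, from 10 to 19).

**Step 9 (key step).** The most likely failure is incomplete facial discrimination at the ylide carbon: reaction through the minor ylide conformer would lower the enantiomeric purity of 18, and the sense of induction rests on analogy. A second loss is a base-induced proton shift in 15 to its enol ether tautomer if 16 is formed too slowly. The fallback sets out from 13 and 6 and returns at 18. It gives up auxiliary control in favour of resolution. Bromide 13 is alkylated with tetrahydrothiophene in the presence of NaBF4 to the unhindered, achiral salt 1-{[4-(benzyloxy)-3,5-dimethoxyphenyl]methyl}thiolan-1-ium tetrafluoroborate F1, whose ylide should form and react faster. Annulation of F1 with 6 under the conditions of step 9 should give the racemic trans product methyl 3-[(2RS,3SR)-2-(4-benzyloxy-3,5-dimethoxyphenyl)-3-(benzyloxymethyl)-7-methoxy-2,3-dihydrobenzofuran-5-yl]propanoate F2. Preparative chromatography on a chiral stationary phase then separates 18 from its enantiomer, methyl 3-[(2R,3S)-2-(4-benzyloxy-3,5-dimethoxyphenyl)-3-(benzyloxymethyl)-7-methoxy-2,3-dihydrobenzofuran-5-yl]propanoate F3, which is set aside.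

**Step 10.** The most likely failure is over-reduction: hydrogenolytic opening of the ring C2–O1 bond, itself a benzylic aryl ether, may compete with the slower cleavage of the primary alkyl benzyl ether. The fallback sets out from 1 and returns at 19. It changes the protecting group so that hydrogen is needed only for the fast-cleaving phenolic benzyl ether. Compound 1 is hydroxyalkylated as in step 1 with commercial (tert-butyldiphenylsilyloxy)acetaldehyde to give methyl 3-{3-[2-(tert-butyldiphenylsilyloxy)-1-hydroxyethyl]-4-hydroxy-5-methoxyphenyl}propanoate F4. Sulfination as in step 2 gives methyl 3-{3-[2-(tert-butyldiphenylsilyloxy)-1-(4-methylphenylsulfonyl)ethyl]-4-hydroxy-5-methoxyphenyl}propanoate F5. Annulation with 14 as in step 9 gives methyl 3-[(2S,3R)-2-(4-benzyloxy-3,5-dimethoxyphenyl)-3-(tert-butyldiphenylsilyloxymethyl)-7-methoxy-2,3-dihydrobenzofuran-5-yl]propanoate F6. Tetrabutylammonium fluoride buffered with acetic acid in THF removes the silyl group while the phenol is still protected, giving methyl 3-[(2S,3R)-2-(4-benzyloxy-3,5-dimethoxyphenyl)-3-(hydroxymethyl)-7-methoxy-2,3-dihydrobenzofuran-5-yl]propanoate F7. A brief hydrogenolysis (H2, Pd/C, EtOAc) then cleaves only the phenolic benzyl ether and gives 19.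

**Step 1.** The most likely failure is low conversion, because the neighbouring methoxy group ties up magnesium, or onward condensation of the product alkoxide with a second phenoxide or a second aldehyde. The fallback sets out from 1 and 2 and returns at 4. It replaces the magnesium phenoxide by a boron template. Compounds 1 and 2 are heated with phenylboronic acid and catalytic propanoic acid in toluene with removal of water. The aryl borate delivers the aldehyde to the ortho carbon and is trapped as methyl 3-[4-(benzyloxymethyl)-8-methoxy-2-phenyl-4H-1,3,2-benzodioxaborin-6-yl]propanoate F8. Transesterification of F8 with propane-1,3-diol releases 4.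

**Step 8.** The most likely failure is slow and incomplete S-alkylation, because the sulfur of 9 is flanked by two secondary carbons, with competing hydrolysis of 13 in the two-phase medium. The fallback sets out from 12 and 9 and returns at 14. It replaces the SN2 alkylation by an ionising one: alcohol 12 is treated with HBF4·OEt2 in CH2Cl2 in the presence of 9, so that the benzylic cation is captured by the sulfide and 14 forms directly, bypassing 13. This fallback makes no new compound (F0).

## Further compounds

F1 | step 9 | 1-{[4-(benzyloxy)-3,5-dimethoxyphenyl]methyl}thiolan-1-ium tetrafluoroborate | COc1cc(C[S+]2CCCC2)cc(OC)c1OCc1ccccc1.F[B-](F)(F)F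
F2 | step 9 | methyl 3-[(2RS,3SR)-2-(4-benzyloxy-3,5-dimethoxyphenyl)-3-(benzyloxymethyl)-7-methoxy-2,3-dihydrobenzofuran-5-yl]propanoate (racemate, both enantiomers written) | COC(=O)CCc1cc(OC)c2c(c1)[C@H](COCc1ccccc1)[C@@H](c1cc(OC)c(OCc3ccccc3)c(OC)c1)O2.COC(=O)CCc1cc(OC)c2c(c1)[C@@H](COCc1ccccc1)[C@H](c1cc(OC)c(OCc3ccccc3)c(OC)c1)O2
F3 | step 9 | methyl 3-[(2R,3S)-2-(4-benzyloxy-3,5-dimethoxyphenyl)-3-(benzyloxymethyl)-7-methoxy-2,3-dihydrobenzofuran-5-yl]propanoate | COC(=O)CCc1cc(OC)c2c(c1)[C@@H](COCc1ccccc1)[C@H](c1cc(OC)c(OCc3ccccc3)c(OC)c1)O2
F4 | step 10 | methyl 3-{3-[2-(tert-butyldiphenylsilyloxy)-1-hydroxyethyl]-4-hydroxy-5-methoxyphenyl}propanoate (racemic) | COC(=O)CCc1cc(OC)c(O)c(c1)C(O)CO[Si](c1ccccc1)(c1ccccc1)C(C)(C)C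
F5 | step 10 | methyl 3-{3-[2-(tert-butyldiphenylsilyloxy)-1-(4-methylphenylsulfonyl)ethyl]-4-hydroxy-5-methoxyphenyl}propanoate (racemic) | COC(=O)CCc1cc(OC)c(O)c(c1)C(CO[Si](c1ccccc1)(c1ccccc1)C(C)(C)C)S(=O)(=O)c1ccc(C)cc1
F6 | step 10 | methyl 3-[(2S,3R)-2-(4-benzyloxy-3,5-dimethoxyphenyl)-3-(tert-butyldiphenylsilyloxymethyl)-7-methoxy-2,3-dihydrobenzofuran-5-yl]propanoate | COC(=O)CCc1cc(OC)c2c(c1)[C@H](CO[Si](c1ccccc1)(c1ccccc1)C(C)(C)C)[C@@H](c1cc(OC)c(OCc3ccccc3)c(OC)c1)O2
F7 | step 10 | methyl 3-[(2S,3R)-2-(4-benzyloxy-3,5-dimethoxyphenyl)-3-(hydroxymethyl)-7-methoxy-2,3-dihydrobenzofuran-5-yl]propanoate | COC(=O)CCc1cc(OC)c2c(c1)[C@H](CO)[C@@H](c1cc(OC)c(OCc3ccccc3)c(OC)c1)O2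
F8 | step 1 | methyl 3-[4-(benzyloxymethyl)-8-methoxy-2-phenyl-4H-1,3,2-benzodioxaborin-6-yl]propanoate (racemic) | COC(=O)CCc1cc(OC)c2OB(c3ccccc3)OC(COCc3ccccc3)c2c1
F0 | step 8 | none | none
A1 | alternative 1 | methyl (2S,3S)-2-(4-benzyloxy-3,5-dimethoxyphenyl)-5-bromo-7-methoxy-2,3-dihydrobenzofuran-3-carboxylate (trans) | Brc1cc(OC)c2c(c1)[C@H](C(=O)OC)[C@@H](c1cc(OC)c(OCc3ccccc3)c(OC)c1)O2
A2 | alternative 1 | methyl 2-{2-[(4-benzyloxy-3,5-dimethoxyphenyl)methoxy]-5-bromo-3-methoxyphenyl}-2-diazoacetate | COC(=O)C(=[N+]=[N-])c1cc(Br)cc(OC)c1OCc1cc(OC)c(OCc2ccccc2)c(OC)c1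
A3 | alternative 2 | methyl 3-[(2S,3R)-2-(4-benzyloxy-3,5-dimethoxyphenyl)-3-(hydroxymethyl)-7-(4,4,5,5-tetramethyl-1,3,2-dioxaborolan-2-yl)-2,3-dihydrobenzofuran-5-yl]propanoate | COC(=O)CCc1cc(B2OC(C)(C)C(C)(C)O2)c2c(c1)[C@H](CO)[C@@H](c1cc(OC)c(OCc3ccccc3)c(OC)c1)O2
A4 | alternative 2 | (R)-[4-(benzyloxy)-3,5-dimethoxyphenyl][(S)-oxiran-2-yl]methanol (erythro) | O[C@H](c1cc(OC)c(OCc2ccccc2)c(OC)c1)[C@@H]1CO1
A5 | alternative 2 | methyl 3-[3-iodo-5-(4,4,5,5-tetramethyl-1,3,2-dioxaborolan-2-yl)-4-(trifluoromethylsulfonyloxy)phenyl]propanoate | COC(=O)CCc1cc(I)c(OS(=O)(=O)C(F)(F)F)c(c1)B1OC(C)(C)C(C)(C)O1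
A6 | alternative 3 | methyl 3-[(2S,3R)-2-(4-benzyloxy-3,5-dimethoxyphenyl)-3-(tert-butyldimethylsilyloxymethyl)-7-methoxy-2,3-dihydrobenzofuran-5-yl]propanoate | COC(=O)CCc1cc(OC)c2c(c1)[C@H](CO[Si](C)(C)C(C)(C)C)[C@@H](c1cc(OC)c(OCc3ccccc3)c(OC)c1)O2
A7 | alternative 3 | methyl 3-{4-bromo-3-[(1S,2R)-1-(4-benzyloxy-3,5-dimethoxyphenyl)-3-(tert-butyldimethylsilyloxy)-1-hydroxypropan-2-yl]-5-methoxyphenyl}propanoate | COC(=O)CCc1cc(OC)c(Br)c(c1)[C@H](CO[Si](C)(C)C(C)(C)C)[C@H](O)c1cc(OC)c(OCc2ccccc2)c(OC)c1
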